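## Structural features

The target is an achiral diaryl ether built from two polyketide-type rings. Ring A is the benzo ring of an isocoumarin (C1 lactone carbonyl, O2, C3 bearing pentyl, C4–H, C4a, C5–H, C6–OH, C7–H, C8–O, C8a). Ring B is an olivetolic acid ring numbered C1' (ether carbon), C2' (OH), C3' (H), C4' (OH), C5' (CO2H), C6' (pentyl). The rings are joined by the O8–C1' bond, which is flanked by the lactone-bearing C8a on one side and by C6' (pentyl) and C2' (OH) on the other, so the ether is tri-ortho-substituted and ring B is hexasubstituted. There are no stereocentres in the target; the only sp3 centres that ever stand next to each other are the transient C1', C5' and C6' of a saturated ring B precursor. Fragile elements are the beta-resorcylic acid at C5' (protodecarboxylation in hot acid), the enol lactone O2–C3=C4 (opened by alkoxide or hydroxide and within reach of a C2' phenoxide) and the very electron-rich C3'–H (halogenation). The real difficulty is the crowded O8–C1' bond together with the unambiguous placing of six different substituents on ring B. The key step uses the fact that C1' lies between the alkyl carbon C6' and the oxygenated C2' of a 2',4'-dioxygenated ring with a carboxyl at C5'. That is the pattern of a 4-carboxy-5-alkylcyclohexane-1,3-dione, so ring B can be grown on the ether oxygen from an alpha-aryloxy enone (C3', C2', C1', C6') and a malonate (C4', C5', carboxyl) and aromatised afterwards.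

## Logic of the disconnections

18 to 17: the O–CH3 bonds at O6 and at the C5' carboxyl are cut. Both oxygen functions are carried as methyl derivatives because ring A comes from a dimethoxyarene and the carboxyl comes from 10. The acid, the most fragile group, then appears only in the last operation. The forward step must remove an aryl methyl ether and a hindered, chelated methyl ester in one Lewis-acid treatment without opening the lactone or losing CO2.

17 to 16: the lactone bond O2–C3 is cut. This turns the pyranone into an o-alkynyl benzoate and removes one ring. The forward step must close 6-endo (oxygen to C3, not to C4) and must expel the ester methyl group.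

16 to 14 and 15: the C4a–C4 bond is cut. The whole C3–C4–pentyl unit becomes a commercial alkyne and ring A is reduced to an aryl bromide. The forward coupling must tolerate two free phenols and must run without strong base, so that the C2' phenol does not attack the ring A ester.

14 to 12 (through 13): no skeletal bond is cut; ring B is taken back by one oxidation level to a cyclohexane-1,3-dione. The regiochemical problem of a hexasubstituted benzene becomes the regiochemistry of an annulation. The forward step must dehydrogenate ring B with exactly one equivalent of oxidant and must not halogenate C3' or ring A. The phenols are left free afterwards, which saves a protection step and leaves less to cleave at the end.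

12 to 9 and 10 (through 11): C5'–C6' and C3'–C4' are cut. Ring B falls into an alpha-aryloxy enone and a three-carbon diester, and the ether bond is already in place on what will become C1'. The forward step needs conjugate addition to a donor-substituted enone and a ring closure that is faster than attack of the C1' enolate on the ring A ester.

9 to 7 and 8: the C1'=C6' double bond is cut. The pentyl chain becomes a commercial aldehyde and the enone becomes a phosphonate. The forward olefination must be mild enough for an enolisable aldehyde; the alkene geometry is irrelevant.

7 to 5 and 6: the O8–C1' bond is cut at an sp3 carbon. The hardest bond of the target becomes an O–H insertion of a carbenoid into a simple phenol, with no aryl–oxygen coupling at a crowded position. The forward step needs the carbenoid to prefer the hydrogen-bonded phenol over the ester carbonyl and the arene.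

5 back to 1 (through 4, 3 and 2): the ortho O–CH3 bond is cut, then the ester O–CH3 bond, then the acid is taken back to the aldehyde, then the C8a–C1 bond is cut. Each operation is a standard functional-group change on a symmetrical commercial arene. The demands are regioselective formylation next to bromine and demethylation of only the ether ortho to the ester.

## Other disconnections considered

Alternative 1: The cut runs through C8–C8a and C4a–C5 of ring A.
- Forward key step: the silyloxy diene A1, whose C1 oxygen already carries ring B, would add to the ester-bearing triple bond of the diynoate A2. The bicyclo[2.2.2]octadiene would then expel its saturated two-carbon bridge on heating (Alder–Rickert) and, after desilylation, leave the o-alkynyl benzoate A3.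
- In its favour: ring A, its ester, its alkyne and a free 6-OH would appear in one operation. The orientation follows from the matched polarisation of the diene (nucleophilic C4 terminus) and the ynoate (electrophilic beta-carbon). No aryl halide, cross-coupling or positive halogen is needed, and no carbanion is ever formed next to an ortho ester. On these points the alternative is the better plan.
- Equal: A3 is the counterpart of 16 and faces the same 6-endo lactonisation, so the endgames are equivalent.
- Against it here: A1 needs a hexasubstituted ring B phenol that already has oxygen at C1', that is, an olivetolate oxidised between its pentyl group and an oxygen. The chosen plan gets this pattern automatically; here it would cost several extra steps. A di-ortho-substituted phenol would then have to be turned into a vinylogous ester and enol-silylated. The second triple bond of A2 and the high extrusion temperature add chemoselectivity questions.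
- Comparison: cleaner mechanism at ring A and more convergent, but probably longer, and it depends on a ring B building block that is harder to make than ring B is in the chosen route.

Alternative 2: The cut runs through C4a–C8a and O2–C1.
- Forward key step: the ketal-masked polycarbonyl dioxinone A4 would undergo amine-induced aldol condensation and aromatisation to ring A. Acid added to the same pot would unmask the C3 ketone and lactonise its enol onto C1, giving the isocoumarin A5.
- In its favour: it is biomimetic and pot-economic, and it needs no metal and no phenol protection. The lactone regiochemistry is fixed because the oxygen-bearing carbon C3 is a ketone from the start. On lactone formation the alternative is the better plan.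
- Equal: both plans make an aromatic ring by late aromatisation of a carbonyl-rich precursor.
- Against it here: A5 contains no ring B, so the O8–C1' bond is still to be made. That would mean arylating the hydrogen-bonded, less reactive 8-OH in the presence of the freer 6-OH with a hexasubstituted, electron-rich ring B partner. Such a tri-ortho-substituted aryl ether coupling has no activating group to help it. Growing ring B on O8 by enolate chemistry would expose the enol lactone to alkoxide.
- Comparison: very short to A5, but it solves the easier half of the molecule. The chosen plan makes the ether first, at an sp3 carbon, and builds the crowded ring around it.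

Alternative 3: The cut runs through C6–C7, C8–C8a and C5–C6.
- Forward key step: irradiation of the diazo ketoester A6 would give, by Wolff rearrangement, a vinylketene that adds the ring B ethynyl ether A7. Four-electron ring opening of the cyclobutenone and six-electron electrocyclisation would then give the phenol A8.
- In its favour: every substituent of ring A is placed by the mechanism, and the O8–C1' bond is carried in from A7. The 6-OH arrives free and the C3 ketone is masked in the side chain, so acid would give the pyranone without an endo/exo question and without demethylating ring A. On these two points the alternative is the better plan.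
- Equal: both plans form the diaryl ether bond before the second ring exists, and the regiochemical security of the annulation is comparable.
- Against it here: A7 is an aryl ethynyl ether of a hexasubstituted phenol. The usual routes to such ethers use strong bases that the ring B ester would not survive, and the ether is sensitive. A6 needs several steps, the photochemistry is dilute, and ring B with oxygen at C1' again has to be made beforehand.
- Comparison: elegant and convergent, but probably several steps longer, with two sensitive partners in place of robust enolate chemistry.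

Key step: step 7

Remark on the chemistry: 9 is drawn as the Z isomer (the E isomer serves equally); 11, 12 and 13 are written as keto tautomers and are diastereomer mixtures whose sp3 centres all vanish in step 8.

Step 1
Reactants: 1 1-bromo-3,5-dimethoxybenzene
Product: 2 2-bromo-4,6-dimethoxybenzaldehyde
Conditions: POCl3, DMF, 0 °C then 90 °C; aq. NaOAc
Reagents that add atoms: N,N-dimethylformamide CN(C)C=O; water O
Why: Vilsmeier–Haack formylation; the chloroiminium ion should attack para to one methoxy group and ortho to the other, which places the future C1 carbon next to bromine.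

Step 2
Reactants: 2 2-bromo-4,6-dimethoxybenzaldehyde
Product: 3 2-bromo-4,6-dimethoxybenzoic acid
Conditions: NaClO2, NaH2PO4, 2-methyl-2-butene, t-BuOH/H2O, rt
Reagents that add atoms: sodium chlorite [Na+].[O-]Cl=O
Why: Pinnick oxidation is selective for the aldehyde; the alkene scavenger removes hypochlorous acid before it can chlorinate the electron-rich ring.

Step 3
Reactants: 3 2-bromo-4,6-dimethoxybenzoic acid
Product: 4 methyl 2-bromo-4,6-dimethoxybenzoate
Conditions: iodomethane, K2CO3, DMF, rt
Reagents that add atoms: iodomethane CI
Why: O-alkylation of the carboxylate (SN2) is not slowed by the two ortho substituents that would hinder a Fischer esterification.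

Step 4
Reactants: 4 methyl 2-bromo-4,6-dimethoxybenzoate
Product: 5 methyl 2-bromo-6-hydroxy-4-methoxybenzoate
Conditions: BCl3, CH2Cl2, −78 °C to 0 °C; H2O
Reagents that add atoms: none
Why: Chelation-controlled demethylation; BCl3 bound to the ester carbonyl delivers chloride only to the ortho methyl ether, and the low temperature should keep the hindered ester and the para ether intact.

Step 5
Reactants: 5 methyl 2-bromo-6-hydroxy-4-methoxybenzoate; 6 dimethyl (1-diazo-2-oxopropyl)phosphonate
Product: 7 methyl 2-bromo-6-{[1-(dimethoxyphosphoryl)-2-oxopropyl]oxy}-4-methoxybenzoate (racemic)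
Conditions: Rh2(OAc)4 (2 mol %), toluene, 80 °C, slow addition of 6
Reagents that add atoms: none
Why: Rhodium-carbenoid O–H insertion of an alpha-diazo-beta-ketophosphonate into a phenol forms the O8–C1' bond at an sp3 carbon, so no aryl ether coupling is needed; the new stereocentre is racemic and is destroyed in step 6.

Step 6
Reactants: 7 methyl 2-bromo-6-{[1-(dimethoxyphosphoryl)-2-oxopropyl]oxy}-4-methoxybenzoate; 8 hexanal
Product: 9 methyl 2-bromo-4-methoxy-6-{[(3Z)-2-oxonon-3-en-3-yl]oxy}benzoate
Conditions: LiCl, DBU, MeCN, 0 °C to rt
Reagents that add atoms: none
Why: Horner–Wadsworth–Emmons olefination under Masamune–Roush conditions, mild enough for an enolisable aldehyde; alpha-aryloxy phosphonates of this kind give enol ethers, the Z isomer is expected to dominate, and either isomer serves in step 7.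

Step 7
Reactants: 9 methyl 2-bromo-4-methoxy-6-{[(3Z)-2-oxonon-3-en-3-yl]oxy}benzoate; 10 dimethyl malonate
Product: 12 methyl 5-[3-bromo-5-methoxy-2-(methoxycarbonyl)phenoxy]-2,4-dioxo-6-pentylcyclohexane-1-carboxylate (diastereomer mixture), via Michael adduct 11 (not isolated)
Conditions: NaOMe (1.3 equiv), MeOH, 0 °C then reflux; cold 1 M HCl
Reagents that add atoms: none
Why: The sodium salt of 10 adds to C6', the only electrophilic alkene carbon of 9 (Michael addition, C5'–C6' bond), and methanol protonates the resulting C1' enolate at once to give 11. Equilibrating methoxide then forms the methyl-ketone enolate at C3', which attacks one malonate ester (C3'–C4' bond) in a 6-(enolendo)-exo-trig Claisen closure; loss of methoxide and deprotonation of the new beta-diketone make the sequence irreversible. The closest known reaction is the Michael–Claisen annulation of non-3-en-2-one with a malonate that underlies olivetol-type rings. Three sp3 centres (C1', C5', C6') arise without control and are all erased in step 8, so none has to be set. The selectivity needed is chemoselectivity between two ketone enolates and three kinds of ester: only the C3' enolate can reach a six-membered beta-diketone that is stabilised as its enolate. Attack of the C1' enolate on the ring A ester (5-exo-trig) would need a tertiary, aryloxy-stabilised carbon to add to a 2,6-disubstituted, donor-deactivated benzoate and would lead to a non-enolisable ketone. The protic medium shortens the life of the C1' enolate formed in the Michael step, and aryloxide is too poor a leaving group at C1' for a 3-exo-tet displacement by the malonate anion to compete.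

Step 8
Reactants: 12 methyl 5-[3-bromo-5-methoxy-2-(methoxycarbonyl)phenoxy]-2,4-dioxo-6-pentylcyclohexane-1-carboxylate
Product: 14 methyl 3-[3-bromo-5-methoxy-2-(methoxycarbonyl)phenoxy]-4,6-dihydroxy-2-pentylbenzoate, via bromodione 13 (not isolated)
Conditions: Br2 (1.0 equiv), DMF, 0 °C; then 80 °C
Reagents that add atoms: none
Why: Halogenative aromatisation of a dihydroresorcylate: the enolised 1,3-dione is brominated at C3', and heating brings about 1,4-dehydrobromination and tautomerisation to the resorcinol. One equivalent of Br2 at 0 °C should be consumed by the enol before ring A can react, the bromine leaves again as HBr, and the three sp3 centres of 12 disappear.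

Step 9
Reactants: 14 methyl 3-[3-bromo-5-methoxy-2-(methoxycarbonyl)phenoxy]-4,6-dihydroxy-2-pentylbenzoate; 15 hept-1-yne
Product: 16 methyl 3-[3-(hept-1-yn-1-yl)-5-methoxy-2-(methoxycarbonyl)phenoxy]-4,6-dihydroxy-2-pentylbenzoate
Conditions: Pd(PPh3)2Cl2 (5 mol %), CuI (10 mol %), Et3N, DMF, 60 °C, argon
Reagents that add atoms: none
Why: Sonogashira coupling; the ortho ester activates the C–Br bond towards oxidative addition to zerovalent palladium, and both ring A donors are meta to bromine. Free phenols are tolerated by the amine base, and the absence of a strong base keeps the C2' phenol from attacking the ring A ester.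

Step 10
Reactants: 16 methyl 3-[3-(hept-1-yn-1-yl)-5-methoxy-2-(methoxycarbonyl)phenoxy]-4,6-dihydroxy-2-pentylbenzoate
Product: 17 methyl 4,6-dihydroxy-3-[(6-methoxy-1-oxo-3-pentyl-1H-isochromen-8-yl)oxy]-2-pentylbenzoate
Conditions: Ph3PAuNTf2 (5 mol %), CF3CO2H (10 equiv), (CH2Cl)2, 50 °C
Reagents that add atoms: none
Why: Gold-catalysed 6-endo-dig cyclisation of an o-alkynylbenzoate ester: the ester carbonyl oxygen, made more nucleophilic by the para-methoxy and ortho-aryloxy groups, attacks C3 of the activated alkyne, protodeauration follows, and trifluoroacetate removes the methyl group from the 1-methoxyisochromenylium ion. Alkyl-substituted o-alkynylbenzoates close in the six-membered mode under this activation, and the ring B ester and phenols are spectators.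

Step 11
Reactants: 17 methyl 4,6-dihydroxy-3-[(6-methoxy-1-oxo-3-pentyl-1H-isochromen-8-yl)oxy]-2-pentylbenzoate
Product: 18 4,6-dihydroxy-3-[(6-hydroxy-1-oxo-3-pentyl-1H-isochromen-8-yl)oxy]-2-pentylbenzoic acid (target)
Conditions: BBr3 (8 equiv), CH2Cl2, −78 °C to rt; ice-water
Reagents that add atoms: none
Why: BBr3 demethylates the C6 aryl ether and, through the boron chelate with the ortho phenol, dealkylates the hindered, electron-rich methyl ester (boron trihalide cleavage of hindered methyl benzoates by bromide attack on the O-methyl group). The enol lactone and the diaryl ether offer no sp3 carbon to bromide, and the acid stays masked as a boron chelate until cold aqueous work-up, which should limit protodecarboxylation.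

Compound list

1 | 1-bromo-3,5-dimethoxybenzene | COc1cc(Br)cc(OC)c1 | starting material
2 | 2-bromo-4,6-dimethoxybenzaldehyde | COc1cc(Br)c(C=O)c(OC)c1 | intermediate
3 | 2-bromo-4,6-dimethoxybenzoic acid | COc1cc(Br)c(C(=O)O)c(OC)c1 | intermediate
4 | methyl 2-bromo-4,6-dimethoxybenzoate | COc1cc(Br)c(C(=O)OC)c(OC)c1 | intermediate
5 | methyl 2-bromo-6-hydroxy-4-methoxybenzoate | COc1cc(O)c(C(=O)OC)c(Br)c1 | intermediate
6 | dimethyl (1-diazo-2-oxopropyl)phosphonate | COP(=O)(OC)C(=[N+]=[N-])C(C)=O | starting material
7 | methyl 2-bromo-6-{[1-(dimethoxyphosphoryl)-2-oxopropyl]oxy}-4-methoxybenzoate (racemic) | COC(=O)c1c(Br)cc(OC)cc1OC(C(C)=O)P(=O)(OC)OC | intermediate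
8 | hexanal | CCCCCC=O | starting material
9 | methyl 2-bromo-4-methoxy-6-{[(3Z)-2-oxonon-3-en-3-yl]oxy}benzoate | CCCCC/C=C(\Oc1cc(OC)cc(Br)c1C(=O)OC)C(C)=O | intermediate
10 | dimethyl malonate | COC(=O)CC(=O)OC | starting material
11 | Michael adduct, dimethyl 2-{2-[3-bromo-5-methoxy-2-(methoxycarbonyl)phenoxy]-3-oxo-1-pentylbutyl}propanedioate (diastereomer mixture) | CCCCCC(C(Oc1cc(OC)cc(Br)c1C(=O)OC)C(C)=O)C(C(=O)OC)C(=O)OC | intermediate (not isolated)
12 | methyl 5-[3-bromo-5-methoxy-2-(methoxycarbonyl)phenoxy]-2,4-dioxo-6-pentylcyclohexane-1-carboxylate (diastereomer mixture) | CCCCCC1C(Oc2cc(OC)cc(Br)c2C(=O)OC)C(=O)CC(=O)C1C(=O)OC | intermediate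
13 | bromodione, methyl 3-bromo-5-[3-bromo-5-methoxy-2-(methoxycarbonyl)phenoxy]-2,4-dioxo-6-pentylcyclohexane-1-carboxylate (diastereomer mixture) | CCCCCC1C(Oc2cc(OC)cc(Br)c2C(=O)OC)C(=O)C(Br)C(=O)C1C(=O)OC | intermediate (not isolated)
14 | methyl 3-[3-bromo-5-methoxy-2-(methoxycarbonyl)phenoxy]-4,6-dihydroxy-2-pentylbenzoate | CCCCCc1c(Oc2cc(OC)cc(Br)c2C(=O)OC)c(O)cc(O)c1C(=O)OC | intermediate
15 | hept-1-yne | CCCCCC#C | starting material
16 | methyl 3-[3-(hept-1-yn-1-yl)-5-methoxy-2-(methoxycarbonyl)phenoxy]-4,6-dihydroxy-2-pentylbenzoate | CCCCCC#Cc1cc(OC)cc(Oc2c(O)cc(O)c(C(=O)OC)c2CCCCC)c1C(=O)OC | intermediate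
17 | methyl 4,6-dihydroxy-3-[(6-methoxy-1-oxo-3-pentyl-1H-isochromen-8-yl)oxy]-2-pentylbenzoate | CCCCCc1cc2cc(OC)cc(Oc3c(O)cc(O)c(C(=O)OC)c3CCCCC)c2c(=O)o1 | intermediate
18 | 4,6-dihydroxy-3-[(6-hydroxy-1-oxo-3-pentyl-1H-isochromen-8-yl)oxy]-2-pentylbenzoic acid | CCCCCc1cc2cc(O)cc(Oc3c(O)cc(O)c(C(=O)O)c3CCCCC)c2c(=O)o1 | target

Total step count: 11. Longest linear sequence: 11 steps (1 to 18); 6, 8, 10 and 15 enter as purchased reagents.

Steps least certain to work

Step 7 (key step).
- What may go wrong: the Michael adduct may be diverted by attack of its C1' enolate on the ring A ester, followed by retro-Claisen loss of the acetyl group. The C1' position is the more acidic ketone alpha-position, and the wanted closure has to proceed from the small neutral fraction of the malonate. Conjugate addition to an enone that is also an enol ether may also be slow.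
- Fallback: the partners are exchanged. From 5, rhodium-catalysed O–H insertion with methyl 2-diazo-2-(dimethoxyphosphoryl)acetate F1 (from trimethyl phosphonoacetate by diazo transfer) would give methyl 2-bromo-6-[1-(dimethoxyphosphoryl)-2-methoxy-2-oxoethoxy]-4-methoxybenzoate F2. Olefination with 8 would give methyl 2-bromo-4-methoxy-6-{[(2Z)-1-methoxy-1-oxooct-2-en-2-yl]oxy}benzoate F3. Methyl acetoacetate with NaOMe in methanol would then add through its central carbon to C6', giving dimethyl 2-acetyl-4-[3-bromo-5-methoxy-2-(methoxycarbonyl)phenoxy]-3-pentylpentanedioate F4. Claisen closure of the acetyl methyl onto the aryloxy-substituted ester (C2'–C3') gives 12, where the route is rejoined. In this pairing, the classical dihydroorsellinate construction, C1' is alpha to an ester only, so its enolate is far less populated and there is no acetyl group to be lost.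

Step 8.
- What may go wrong: positive bromine may be transferred from the bromodione to C3' of the newly formed resorcinol ring (or to ring A), with incomplete dehydrobromination of the rest. The product is the most electron-rich arene in the flask, and hydrogenolytic clean-up is barred by the ring A bromide.
- Fallback: dehydrogenation without any halogenating agent. From 12, double enol silylation (TMSOTf, Et3N, CH2Cl2, 0 °C) would give methyl 5-[3-bromo-5-methoxy-2-(methoxycarbonyl)phenoxy]-6-pentyl-2,4-bis[(trimethylsilyl)oxy]cyclohexa-1,3-diene-1-carboxylate F5. DDQ in benzene at room temperature would aromatise this cyclohexadiene by hydride abstraction to methyl 3-[3-bromo-5-methoxy-2-(methoxycarbonyl)phenoxy]-2-pentyl-4,6-bis[(trimethylsilyl)oxy]benzoate F6. Methanolic work-up would then return 14.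

Step 10.
- What may go wrong: the reaction may stall at the O-methyl isochromenylium stage, with hydrolytic ring opening or methyl transfer to the ring B phenols on work-up, because expulsion of a methyl group needs a nucleophile. Closure in the 5-exo sense is the other possible failure.
- Fallback: the oxygen-accepting carbon is installed as a ketone, so that neither question arises. From 14, palladium-catalysed arylation (PdCl2[P(o-tolyl)3]2, Bu3SnF, toluene, 100 °C) of the tin enolate generated from trimethyl[(hept-1-en-2-yl)oxy]silane F7 (from heptan-2-one, LiN(iPr)2, Me3SiCl, −78 °C) would give methyl 4,6-dihydroxy-3-[5-methoxy-2-(methoxycarbonyl)-3-(2-oxoheptyl)phenoxy]-2-pentylbenzoate F8. TsOH in refluxing toluene would close the enol lactone with loss of methanol and arrive at 17.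

Step 11.
- What may go wrong: cleavage of the chelated methyl ester may be incomplete, or the freed beta-resorcylic acid may lose CO2 during long exposure to Lewis acid and HBr. Ester dealkylation is the slowest of the cleavages and the product acid is activated for ipso-protonation.
- Fallback: the two cleavages are separated. From 17, BBr3 held at 0 °C would be stopped at methyl 4,6-dihydroxy-3-[(6-hydroxy-1-oxo-3-pentyl-1H-isochromen-8-yl)oxy]-2-pentylbenzoate F9. The ester would then be dealkylated under neutral conditions by iodide (LiI, EtOAc, reflux), and cold dilute HCl would release 18.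

Further compounds

F1 | step 7 | methyl 2-diazo-2-(dimethoxyphosphoryl)acetate | COC(=O)C(=[N+]=[N-])P(=O)(OC)OC
F2 | step 7 | methyl 2-bromo-6-[1-(dimethoxyphosphoryl)-2-methoxy-2-oxoethoxy]-4-methoxybenzoate (racemic) | COC(=O)C(Oc1cc(OC)cc(Br)c1C(=O)OC)P(=O)(OC)OC
F3 | step 7 | methyl 2-bromo-4-methoxy-6-{[(2Z)-1-methoxy-1-oxooct-2-en-2-yl]oxy}benzoate | CCCCC/C=C(\Oc1cc(OC)cc(Br)c1C(=O)OC)C(=O)OC
F4 | step 7 | dimethyl 2-acetyl-4-[3-bromo-5-methoxy-2-(methoxycarbonyl)phenoxy]-3-pentylpentanedioate (diastereomer mixture) | CCCCCC(C(Oc1cc(OC)cc(Br)c1C(=O)OC)C(=O)OC)C(C(C)=O)C(=O)OC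
F5 | step 8 | methyl 5-[3-bromo-5-methoxy-2-(methoxycarbonyl)phenoxy]-6-pentyl-2,4-bis[(trimethylsilyl)oxy]cyclohexa-1,3-diene-1-carboxylate (diastereomer mixture) | CCCCCC1C(Oc2cc(OC)cc(Br)c2C(=O)OC)C(O[Si](C)(C)C)=CC(O[Si](C)(C)C)=C1C(=O)OC
F6 | step 8 | methyl 3-[3-bromo-5-methoxy-2-(methoxycarbonyl)phenoxy]-2-pentyl-4,6-bis[(trimethylsilyl)oxy]benzoate | CCCCCc1c(Oc2cc(OC)cc(Br)c2C(=O)OC)c(O[Si](C)(C)C)cc(O[Si](C)(C)C)c1C(=O)OC
F7 | step 10 | trimethyl[(hept-1-en-2-yl)oxy]silane | CCCCCC(=C)O[Si](C)(C)C
F8 | step 10 | methyl 4,6-dihydroxy-3-[5-methoxy-2-(methoxycarbonyl)-3-(2-oxoheptyl)phenoxy]-2-pentylbenzoate | CCCCCC(=O)Cc1cc(OC)cc(Oc2c(O)cc(O)c(C(=O)OC)c2CCCCC)c1C(=O)OC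
F9 | step 11 | methyl 4,6-dihydroxy-3-[(6-hydroxy-1-oxo-3-pentyl-1H-isochromen-8-yl)oxy]-2-pentylbenzoate | CCCCCc1cc2cc(O)cc(Oc3c(O)cc(O)c(C(=O)OC)c3CCCCC)c2c(=O)o1
A1 | alternative 1 | methyl 3-({3-[(tert-butyldimethylsilyl)oxy]cyclohexa-1,3-dien-1-yl}oxy)-4,6-dimethoxy-2-pentylbenzoate | CCCCCc1c(OC2=CC(O[Si](C)(C)C(C)(C)C)=CCC2)c(OC)cc(OC)c1C(=O)OC
A2 | alternative 1 | methyl deca-2,4-diynoate | CCCCCC#CC#CC(=O)OC
A3 | alternative 1 | methyl 3-[3-(hept-1-yn-1-yl)-5-hydroxy-2-(methoxycarbonyl)phenoxy]-4,6-dimethoxy-2-pentylbenzoate | CCCCCC#Cc1cc(O)cc(Oc2c(OC)cc(OC)c(C(=O)OC)c2CCCCC)c1C(=O)OC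
A4 | alternative 2 | 2,2-dimethyl-6-[2,4-dioxo-5-(2-pentyl-1,3-dioxolan-2-yl)pentyl]-4H-1,3-dioxin-4-one | CCCCCC1(CC(=O)CC(=O)CC2=CC(=O)OC(C)(C)O2)OCCO1
A5 | alternative 2 | 6,8-dihydroxy-3-pentyl-1H-isochromen-1-one | CCCCCc1cc2cc(O)cc(O)c2c(=O)o1
A6 | alternative 3 | ethyl 2-diazo-4-methylidene-3-oxo-5-(2-pentyl-1,3-dioxolan-2-yl)pentanoate | CCCCCC1(CC(=C)C(=O)C(=[N+]=[N-])C(=O)OCC)OCCO1
A7 | alternative 3 | methyl 3-(ethynyloxy)-4,6-dimethoxy-2-pentylbenzoate | C#COc1c(OC)cc(OC)c(C(=O)OC)c1CCCCC
A8 | alternative 3 | ethyl 2-[2,4-dimethoxy-5-(methoxycarbonyl)-6-pentylphenoxy]-4-hydroxy-6-[(2-pentyl-1,3-dioxolan-2-yl)methyl]benzoate | CCOC(=O)c1c(Oc2c(OC)cc(OC)c(C(=O)OC)c2CCCCC)cc(O)cc1CC1(CCCCC)OCCO1
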